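**Retrosynthetic overview**

1. Feature used: in the lactone ring (O1, carbonyl C2, methylene-bearing C3, acid-bearing C4, chain-bearing C5) the carbons C2–C3–C4–C5 form an unbroken four-carbon chain bridged at its ends by O1. Removing O1 leaves a trans-2-alkyl-3-substituted cyclobutanone that already holds both stereocentres.
2. Last operations: the exocyclic CH2 on C3 (carboxylation, then decarboxylative Mannich methylenation) and the terminal acetate; the C4 acid comes from a CH2OBn group.
3. Key disconnection: the O1–C5 bond, made by Baeyer–Villiger oxygen insertion into (2R,3S)-2-(13-acetoxytridecyl)-3-(benzyloxymethyl)cyclobutanone.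
4. The cyclobutanone comes from a [2+2] cycloaddition of the keteniminium ion of a 15-acetoxypentadecanoyl trans-2,5-dimethylpyrrolidine amide with allyl benzyl ether; the auxiliary sets the CH2OBn carbon and equilibration sets the chain carbon.
5. Ring order: the four-membered carbocycle first (step 3), then its expansion to the five-membered lactone (step 5), the only ring of the target.

Key step: step 5

**Remarks on the chemistry (assumptions)**

- The sense of induction of the C2-symmetric auxiliary with this monosubstituted alkene is to be established on the first run: the amine enantiomer that gives the (3S) ring carbon is used in steps 2 and 3.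
- The primary acetate is not expected to survive MeOMgOCO2Me at 130 °C (magnesium methoxide transesterification). Steps 8 and 9 are therefore written for the free alcohol, and the acetate is put back in step 10.
- 15-Hydroxypentadecanoic acid is taken as a commercial starting material; it is also the saponification product of 15-pentadecanolide.

**Route**

Step 1
Reactants: 1 15-hydroxypentadecanoic acid
Product: 2 15-acetoxypentadecanoic acid
Conditions: Ac2O, pyridine, DMAP (cat.), CH2Cl2, 0 °C to rt; then H2O/THF, rt
Reagents that add atoms: acetic anhydride, CC(=O)OC(C)=O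
Why: DMAP-catalysed O-acetylation of the primary alcohol should proceed cleanly, the mixed anhydride at the acid being hydrolysed in the aqueous stage, so the acetate protects the hydroxyl through the Tf2O, peracid and CrO3 steps.

Step 2
Reactants: 2 15-acetoxypentadecanoic acid; 3 trans-2,5-dimethylpyrrolidine (enantiomer that gives 9 in step 3)
Product: 5 15-(trans-2,5-dimethylpyrrolidin-1-yl)-15-oxopentadecyl acetate, via 15-acetoxypentadecanoyl chloride 4 (not isolated)
Conditions: (COCl)2, DMF (cat.), CH2Cl2, 0 °C to rt, evaporate; then 3, Et3N, CH2Cl2, 0 °C to rt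
Reagents that add atoms: oxalyl chloride, O=C(Cl)C(Cl)=O (supplies only the chlorine of 4; no reagent atom remains in 5)
Why: Acid chloride formation under Vilsmeier catalysis followed by N-acylation is the dependable way to acylate an α,α'-disubstituted secondary amine; the acetate and the two stereocentres of the amine are untouched.

Step 3
Reactants: 5 15-(trans-2,5-dimethylpyrrolidin-1-yl)-15-oxopentadecyl acetate; 6 allyl benzyl ether
Product: 9 (3S)-2-(13-acetoxytridecyl)-3-(benzyloxymethyl)cyclobutanone as a mixture of C2 epimers, via keteniminium triflate 7 (not isolated), via cyclobutaniminium triflate 8 (not isolated)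
Conditions: Tf2O, 2,4,6-collidine (slow addition), 6 (3 equiv), ClCH2CH2Cl, −20 °C to reflux; then aq. NaHCO3, CH2Cl2, rt
Reagents that add atoms: water, O (the carbonyl oxygen of 9); triflic anhydride, O=S(=O)(OS(=O)(=O)C(F)(F)F)C(F)(F)F (supplies only the triflate counter-ion of 7 and 8)
Why: Keteniminium–alkene [2+2] cycloaddition: Tf2O O-triflates the amide and collidine removes an α-proton to give 7, whose central carbon bonds to the terminal CH2 of the alkene and whose α-carbon then closes onto the internal carbon, so the CH2OBn carbon becomes C3; the C2-symmetric pyrrolidine gives one keteniminium geometry and shields one face, which with the appropriate amine enantiomer should set C3 as S, while C2 forms as both epimers and bicarbonate hydrolysis of 8 releases the ketone and the amine.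

Step 4
Reactants: 9 (3S)-2-(13-acetoxytridecyl)-3-(benzyloxymethyl)cyclobutanone as a mixture of C2 epimers
Product: 10 (2R,3S)-2-(13-acetoxytridecyl)-3-(benzyloxymethyl)cyclobutanone (trans)
Conditions: DBU (0.1 equiv), CH2Cl2, rt
Reagents that add atoms: none
Why: Base-mediated epimerisation through the enolate at C2 (thermodynamic equilibration) should converge on the trans isomer, in which both substituents are pseudo-equatorial; C3 is not enolisable and keeps its configuration, which fixes C2 as R.

Step 5
Reactants: 10 (2R,3S)-2-(13-acetoxytridecyl)-3-(benzyloxymethyl)cyclobutanone (trans)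
Product: 11 (4R,5R)-5-(13-acetoxytridecyl)-4-(benzyloxymethyl)dihydrofuran-2(3H)-one
Conditions: mCPBA (1.3 equiv), CH2Cl2, 0 °C to rt
Reagents that add atoms: 3-chloroperoxybenzoic acid (mCPBA), OOC(=O)c1cccc(Cl)c1
Why: The peracid adds to the strained carbonyl to give the tetrahedral peroxy adduct, and the ring bond from the carbonyl carbon to C2 that lies antiperiplanar to the O–O bond shifts to oxygen as 3-chlorobenzoate leaves (Baeyer–Villiger oxidation; closest precedent is the oxidation of 2-alkylcyclobutanones to 5-alkyl-γ-butyrolactones). The five-membered lactone is closed by ring expansion, a 1,2-shift that inserts O1 between the carbonyl carbon and the chain-bearing carbon, not by cyclisation of an open chain. No stereocentre is created: the migrating carbon keeps its configuration (retention) and the CH2OBn carbon is a spectator, so the trans relation of 10 becomes the (4R,5R) arrangement of 11. The step needs migration of the chain-bearing CH in preference to the ring CH2, and the higher migratory aptitude of the secondary carbon secures this. It also needs chemoselectivity, which rests on the high electrophilicity of the four-membered ketone (relief of angle strain on addition), so the acetate, the benzyl ether and the arene should be left alone under these mild conditions.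

Step 6
Reactants: 11 (4R,5R)-5-(13-acetoxytridecyl)-4-(benzyloxymethyl)dihydrofuran-2(3H)-one
Product: 12 (4R,5R)-5-(13-acetoxytridecyl)-4-(hydroxymethyl)dihydrofuran-2(3H)-one
Conditions: H2 (1 atm), 10% Pd/C, EtOAc, rt
Reagents that add atoms: none
Why: Catalytic hydrogenolysis of the benzyl ether should free the primary alcohol under neutral conditions that leave the lactone, the acetate and both stereocentres unchanged.

Step 7
Reactants: 12 (4R,5R)-5-(13-acetoxytridecyl)-4-(hydroxymethyl)dihydrofuran-2(3H)-one
Product: 13 (2R,3S)-2-(13-acetoxytridecyl)-5-oxotetrahydrofuran-3-carboxylic acid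
Conditions: CrO3, H2SO4, H2O, acetone, 0 °C
Reagents that add atoms: chromium trioxide, O=[Cr](=O)=O; water, O (the new carboxyl oxygen enters through the aldehyde hydrate)
Why: Jones oxidation should take the primary alcohol through the aldehyde hydrate to the acid in an acidic medium that avoids base-induced epimerisation or translactonisation and spares the acetate and the lactone.

Step 8
Reactants: 13 (2R,3S)-2-(13-acetoxytridecyl)-5-oxotetrahydrofuran-3-carboxylic acid
Product: 14 (2R,3S,4R)-2-(13-hydroxytridecyl)-5-oxotetrahydrofuran-3,4-dicarboxylic acid (all-trans; the malonate-type centre is epimerisable)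
Conditions: MeOMgOCO2Me (2 M in DMF, excess), 130 °C, N2; then cold aq. HCl, EtOAc; crude product used at once
Reagents that add atoms: methyl magnesium carbonate (MeOMgOCO2Me), COC(=O)O[Mg]OC
Why: Carboxylation with methyl magnesium carbonate: the magnesium carboxylate of the ring acid assists enolisation of the lactone α-CH2 and the enolate is trapped as a magnesium chelate of the malonic half-acid, a reaction type established for 5-oxotetrahydrofuran-3-carboxylic acids; the hot magnesium methoxide medium should at the same time transesterify the acetate off, and the new centre is removed again in step 9.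

Step 9
Reactants: 14 (2R,3S,4R)-2-(13-hydroxytridecyl)-5-oxotetrahydrofuran-3,4-dicarboxylic acid
Product: 15 (2R,3S)-2-(13-hydroxytridecyl)-4-methylidene-5-oxotetrahydrofuran-3-carboxylic acid
Conditions: aq. HCHO (37%), PhNHMe, NaOAc, AcOH, rt
Reagents that add atoms: formaldehyde, C=O
Why: Mannich reaction of the malonic half-acid with the iminium ion from formaldehyde and N-methylaniline, followed by decarboxylative elimination of the amine (decarboxylative methylenation), should place the exocyclic alkene on the lactone α-carbon only, and the buffered acidic medium should not epimerise the acid-bearing carbon or move the double bond into the ring.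

Step 10
Reactants: 15 (2R,3S)-2-(13-hydroxytridecyl)-4-methylidene-5-oxotetrahydrofuran-3-carboxylic acid
Product: 16 (2R,3S)-2-(13-acetoxytridecyl)-4-methylidene-5-oxotetrahydrofuran-3-carboxylic acid (target)
Conditions: vinyl acetate, Novozym 435 (immobilised Candida antarctica lipase B), t-BuOMe, 30 °C
Reagents that add atoms: vinyl acetate, C=COC(C)=O
Why: Lipase-catalysed transesterification with an enol ester (irreversible, since the vinyl alcohol tautomerises to acetaldehyde) should acetylate the unhindered primary alcohol under neutral conditions, while the hindered ring-bound acid is a poor acyl donor for the enzyme and the base-sensitive α-methylene lactone sees no amine; any 16 already formed in step 9 passes through unchanged.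

**Compound list**

1 | 15-hydroxypentadecanoic acid | OCCCCCCCCCCCCCCC(=O)O | starting material
2 | 15-acetoxypentadecanoic acid | CC(=O)OCCCCCCCCCCCCCCC(=O)O | intermediate
3 | trans-2,5-dimethylpyrrolidine (one enantiomer; the structures of 3, 5, 7 and 8 do not show its hand) | CC1CCC(C)N1 | starting material
4 | 15-acetoxypentadecanoyl chloride | CC(=O)OCCCCCCCCCCCCCCC(=O)Cl | intermediate (not isolated)
5 | 15-(trans-2,5-dimethylpyrrolidin-1-yl)-15-oxopentadecyl acetate | CC1CCC(C)N1C(=O)CCCCCCCCCCCCCCOC(C)=O | intermediate
6 | allyl benzyl ether | C=CCOCc1ccccc1 | starting material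
7 | 1-(15-acetoxypentadec-1-enylidene)-trans-2,5-dimethylpyrrolidinium triflate (keteniminium triflate) | CC1CCC(C)[N+]1=C=CCCCCCCCCCCCCCOC(C)=O.[O-]S(=O)(=O)C(F)(F)F | intermediate (not isolated)
8 | 1-[(3S)-2-(13-acetoxytridecyl)-3-(benzyloxymethyl)cyclobutylidene]-trans-2,5-dimethylpyrrolidinium triflate, both C2 epimers of the four-membered ring (cyclobutaniminium triflate) | CC1CCC(C)[N+]1=C1C(CCCCCCCCCCCCCOC(C)=O)[C@@H](COCc2ccccc2)C1.[O-]S(=O)(=O)C(F)(F)F | intermediate (not isolated)
9 | (3S)-2-(13-acetoxytridecyl)-3-(benzyloxymethyl)cyclobutanone, mixture of C2 epimers (C2 left unspecified) | O=C1C(CCCCCCCCCCCCCOC(C)=O)[C@@H](COCc2ccccc2)C1 | intermediate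
10 | (2R,3S)-2-(13-acetoxytridecyl)-3-(benzyloxymethyl)cyclobutanone (trans) | O=C1[C@H](CCCCCCCCCCCCCOC(C)=O)[C@@H](COCc2ccccc2)C1 | intermediate
11 | (4R,5R)-5-(13-acetoxytridecyl)-4-(benzyloxymethyl)dihydrofuran-2(3H)-one | O=C1O[C@H](CCCCCCCCCCCCCOC(C)=O)[C@@H](COCc2ccccc2)C1 | intermediate
12 | (4R,5R)-5-(13-acetoxytridecyl)-4-(hydroxymethyl)dihydrofuran-2(3H)-one | O=C1O[C@H](CCCCCCCCCCCCCOC(C)=O)[C@@H](CO)C1 | intermediate
13 | (2R,3S)-2-(13-acetoxytridecyl)-5-oxotetrahydrofuran-3-carboxylic acid | O=C1O[C@H](CCCCCCCCCCCCCOC(C)=O)[C@@H](C(=O)O)C1 | intermediate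
14 | (2R,3S,4R)-2-(13-hydroxytridecyl)-5-oxotetrahydrofuran-3,4-dicarboxylic acid | O=C1O[C@H](CCCCCCCCCCCCCO)[C@@H](C(=O)O)[C@@H]1C(=O)O | intermediate
15 | (2R,3S)-2-(13-hydroxytridecyl)-4-methylidene-5-oxotetrahydrofuran-3-carboxylic acid | C=C1C(=O)O[C@H](CCCCCCCCCCCCCO)[C@H]1C(=O)O | intermediate
16 | (2R,3S)-2-(13-acetoxytridecyl)-4-methylidene-5-oxotetrahydrofuran-3-carboxylic acid | C=C1C(=O)O[C@H](CCCCCCCCCCCCCOC(C)=O)[C@H]1C(=O)O | target

**Step count**

Total steps: 10. Longest linear sequence: 10 steps (1 to 16).

**Steps most likely to fail, with fallbacks**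

Step 3 (asymmetric keteniminium cycloaddition). The auxiliary may discriminate poorly between the two faces of a monosubstituted, conformationally free alkene. The hindered keteniminium ion may also add so slowly that self-condensation of the activated amide takes over. The fallback sets out from acid 2 and ether 6 and comes back at ketone 10. Acid 2 is converted through chloride 4 with pyrrolidine and Et3N into 15-oxo-15-(pyrrolidin-1-yl)pentadecyl acetate F1. Tf2O and 2,4,6-collidine turn this into the achiral, unhindered keteniminium triflate F2, which adds to 6 to give the racemic cyclobutaniminium triflate F3. Bicarbonate hydrolysis gives the racemic ketone as C2 epimers F4, and DBU equilibrates it to the racemic trans ketone F5. The enantiomers of F5 are separated by preparative chromatography on a chiral stationary phase (supercritical CO2 with an alcohol modifier); the (2R,3S) enantiomer is 10.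

Step 8 (carboxylation with methyl magnesium carbonate). Enolisation and carboxylation at the lactone α-carbon may be incomplete. The malonic half-acid may lose CO2 during the acidic work-up before it is trapped. The freed primary alkoxide may exchange with the lactone at 130 °C and give oligomers. The fallback sets out from 13 and comes back at 15, replacing steps 8 and 9 by a Mannich reaction of a preformed enolate. LiOH in THF/H2O removes the acetate and opens the lactone, and acidification with HCl recloses the γ-lactone to give (2R,3S)-2-(13-hydroxytridecyl)-5-oxotetrahydrofuran-3-carboxylic acid F6. LiN(SiMe3)2 (3.3 equiv, THF, −78 °C) forms the alkoxide–carboxylate–lactone enolate, and dimethylmethyleneammonium iodide aminomethylates it to (2R,3S,4R)-4-[(dimethylamino)methyl]-2-(13-hydroxytridecyl)-5-oxotetrahydrofuran-3-carboxylic acid F7. MeI quaternises the amine to the trimethylammonium iodide F8, and aq. NaHCO3 eliminates trimethylamine to give 15.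

Step 10 (enzymatic acetylation). Acyl transfer may be slow because the free acid inhibits the enzyme or the α-methylene lactone alkylates it. The carboxylic acid may also be drawn into ester formation and give oligomers. The fallback sets out from 15 and comes back at 16. Ac2O with catalytic Sc(OTf)3 in MeCN at 0 °C acetylates the alcohol and converts the acid into the mixed anhydride, acetic (2R,3S)-2-(13-acetoxytridecyl)-4-methylidene-5-oxotetrahydrofuran-3-carboxylic anhydride F9. Stirring the crude product in THF/H2O at rt hydrolyses the much more labile mixed anhydride and leaves the alkyl acetate, giving 16 without any amine base that could move the double bond into the ring.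

**Further compounds**

F1 | step 3 | 15-oxo-15-(pyrrolidin-1-yl)pentadecyl acetate | O=C(CCCCCCCCCCCCCCOC(C)=O)N1CCCC1
F2 | step 3 | 1-(15-acetoxypentadec-1-enylidene)pyrrolidinium triflate | CC(=O)OCCCCCCCCCCCCCC=C=[N+]1CCCC1.[O-]S(=O)(=O)C(F)(F)F
F3 | step 3 | 1-[2-(13-acetoxytridecyl)-3-(benzyloxymethyl)cyclobutylidene]pyrrolidinium triflate, racemic, both C2 epimers | CC(=O)OCCCCCCCCCCCCCC1C(COCc2ccccc2)CC1=[N+]1CCCC1.[O-]S(=O)(=O)C(F)(F)F
F4 | step 3 | 2-(13-acetoxytridecyl)-3-(benzyloxymethyl)cyclobutanone, racemic, both C2 epimers | O=C1C(CCCCCCCCCCCCCOC(C)=O)C(COCc2ccccc2)C1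
F5 | step 3 | racemic trans-2-(13-acetoxytridecyl)-3-(benzyloxymethyl)cyclobutanone (both enantiomers written) | O=C1[C@H](CCCCCCCCCCCCCOC(C)=O)[C@@H](COCc2ccccc2)C1.O=C1[C@@H](CCCCCCCCCCCCCOC(C)=O)[C@H](COCc2ccccc2)C1
F6 | step 8 | (2R,3S)-2-(13-hydroxytridecyl)-5-oxotetrahydrofuran-3-carboxylic acid | O=C1O[C@H](CCCCCCCCCCCCCO)[C@@H](C(=O)O)C1
F7 | step 8 | (2R,3S,4R)-4-[(dimethylamino)methyl]-2-(13-hydroxytridecyl)-5-oxotetrahydrofuran-3-carboxylic acid | O=C1O[C@H](CCCCCCCCCCCCCO)[C@@H](C(=O)O)[C@@H]1CN(C)C
F8 | step 8 | [(2R,3S,4R)-3-carboxy-2-(13-hydroxytridecyl)-5-oxotetrahydrofuran-4-yl]methyl-trimethylammonium iodide | O=C1O[C@H](CCCCCCCCCCCCCO)[C@@H](C(=O)O)[C@@H]1C[N+](C)(C)C.[I-]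
F9 | step 10 | acetic (2R,3S)-2-(13-acetoxytridecyl)-4-methylidene-5-oxotetrahydrofuran-3-carboxylic anhydride | C=C1C(=O)O[C@H](CCCCCCCCCCCCCOC(C)=O)[C@H]1C(=O)OC(C)=O
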